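**Plan**

- Retrosynthesis: the chroman ether bond O1–C2 is cut first, then C2–C3 (one-carbon insertion into a C–B bond), then C3–C1′ and C3–C4 together at one boron atom, and last C4–C4a (aryl shift onto a chloromethylboron unit). Side cuts are the C6–prenyl bond and the pyran ring of ring B.
- Enabling feature: C3 is a methine whose three non-hydrogen neighbours are all carbon (C2, C4 and C1′ of ring B), and the congested ring A is separated from it by the C4 methylene. A boron atom can therefore collect the ring A benzyl group, a CHCl carbenoid carbon and the ring B aryl nucleophile and join them at C3.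
- Forward: ring A is desymmetrised (prenyl, then CH2–B) and the ring B chromene is made by propargyl Claisen cyclisation. The three components are then joined at C3, C2 is inserted, and the chroman ring (ring C) is closed last.
- Stereochemistry: the only stereocentre, C3, is set by the (R,R)-1,2-dicyclohexylethane-1,2-diol on boron in the first 1,2-migration. Every later step is stereospecific or remote from C3.

Key step: step 10

Assumption: (R,R)-1,2-diol boronic esters are taken to give (αS)-α-chloro boronic esters with LiCHCl2/ZnCl2, as is the rule for C2-symmetric diol esters; if the sense were opposite here, the (S,S)-diol would be used and nothing else would change.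

Abbreviations: TIPS = triisopropylsilyl. Atom numbers are those of the isoflavan (O1, C2, C3, C4, C4a–C8a; C1′ = chromene C8).

**Route**

Step 1
Reactants: 1 5-methoxybenzene-1,3-diol (5-methoxyresorcinol)
Product: 2 1-methoxy-3,5-bis(triisopropylsilyloxy)benzene
Conditions: TIPSCl (2.3 equiv), imidazole, DMF, rt
Reagents that add atoms: chlorotriisopropylsilane, CC(C)[Si](Cl)(C(C)C)C(C)C
Why: Imidazole-mediated silylation of two unhindered phenols is routine, and the aryl TIPS ethers tolerate the organolithium, Grignard and borate chemistry that follows and are removed by fluoride at the end.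

Step 2
Reactants: 2 1-methoxy-3,5-bis(triisopropylsilyloxy)benzene
Product: 4 2,4-dibromo-3-methoxy-1,5-bis(triisopropylsilyloxy)benzene, via monobromide 3 (not isolated)
Conditions: NBS (2.05 equiv), CH2Cl2, −40 to 0 °C, dark
Reagents that add atoms: N-bromosuccinimide, O=C1CCC(=O)N1Br
Why: Electrophilic aromatic bromination of the highly activated ring should occur twice at the two equivalent carbons flanked by OMe and one OTIPS group, because the third free carbon lies between two bulky silyloxy groups.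

Step 3
Reactants: 4 2,4-dibromo-3-methoxy-1,5-bis(triisopropylsilyloxy)benzene, 5 1-bromo-3-methylbut-2-ene (prenyl bromide)
Product: 7 2-bromo-3-methoxy-4-(3-methylbut-2-enyl)-1,5-bis(triisopropylsilyloxy)benzene, via aryllithium 6 (not isolated)
Conditions: n-BuLi (1.0 equiv), THF, −78 °C; CuBr·SMe2 (10 mol %), 5 (1.5 equiv), −78 to 0 °C
Reagents that add atoms: none
Why: One equivalent of n-BuLi should exchange a single bromine of the symmetrical dibromide (bromine–lithium exchange), and copper-catalysed allylic substitution of prenyl bromide by the aryllithium should take place at the primary carbon to give the linear prenyl group.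

Step 4
Reactants: 8 (1R,2R)-1,2-dicyclohexylethane-1,2-diol
Product: 11 (4R,5R)-2-(chloromethyl)-4,5-dicyclohexyl-1,3,2-dioxaborolane, via lithium chloromethyl borate 9 (not isolated), via diisopropyl chloromethylboronate 10 (not isolated)
Conditions: B(OiPr)3, BrCH2Cl, n-BuLi, THF, −78 °C; HCl (Et2O), −78 °C to rt; then 8, rt, volatiles removed
Reagents that add atoms: triisopropyl borate, CC(C)OB(OC(C)C)OC(C)C; bromochloromethane, ClCBr
Why: Chloromethyllithium made in the presence of the borate is trapped on boron, acid releases the diisopropyl ester, and transesterification with the 1,2-diol gives the five-membered dioxaborolane, which is the standard preparation of chloromethylboronic esters.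

Step 5
Reactants: 7 2-bromo-3-methoxy-4-(3-methylbut-2-enyl)-1,5-bis(triisopropylsilyloxy)benzene, 11 (4R,5R)-2-(chloromethyl)-4,5-dicyclohexyl-1,3,2-dioxaborolane
Product: 14 (4R,5R)-4,5-dicyclohexyl-2-[2-methoxy-3-(3-methylbut-2-enyl)-4,6-bis(triisopropylsilyloxy)benzyl]-1,3,2-dioxaborolane, via aryllithium 12 (not isolated), via aryl chloromethyl borate 13 (not isolated)
Conditions: n-BuLi (1.05 equiv), THF, −78 °C; 11 (1.1 equiv), −78 °C to rt
Reagents that add atoms: none
Why: Bromine–lithium exchange and addition of the aryllithium to boron give a borate whose aryl group shifts to the CH2Cl carbon with loss of chloride on warming (1,2-metallate rearrangement of a halomethyl borate), which forms C4–C4a without a benzylic halide of the electron-rich ring.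

Step 6
Reactants: 15 4-bromobenzene-1,3-diol (4-bromoresorcinol)
Product: 16 2-bromo-5-(triisopropylsilyloxy)phenol
Conditions: TIPSCl (1.0 equiv), imidazole, CH2Cl2, 0 °C
Reagents that add atoms: chlorotriisopropylsilane, CC(C)[Si](Cl)(C(C)C)C(C)C
Why: The hydroxyl para to bromine is the unhindered one, so one equivalent of the bulky silyl chloride should silylate it in preference to the hydroxyl beside bromine (sterically controlled mono-silylation).

Step 7
Reactants: 16 2-bromo-5-(triisopropylsilyloxy)phenol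
Product: 17 1-bromo-2-(2-methylbut-3-yn-2-yloxy)-4-(triisopropylsilyloxy)benzene
Conditions: 3-chloro-3-methylbut-1-yne, DBU, CuCl2·2H2O (cat.), MeCN, 0 °C
Reagents that add atoms: 3-chloro-3-methylbut-1-yne, C#CC(C)(C)Cl
Why: Copper-catalysed O-alkylation of a phenol with a tertiary propargylic chloride is the standard entry to aryl 1,1-dimethylpropargyl ethers and is mild enough for the aryl silyl ether.

Step 8
Reactants: 17 1-bromo-2-(2-methylbut-3-yn-2-yloxy)-4-(triisopropylsilyloxy)benzene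
Product: 19 8-bromo-2,2-dimethyl-5-(triisopropylsilyloxy)-2H-chromene, via allenylphenol 18 (not isolated)
Conditions: PhNEt2, 190 °C
Reagents that add atoms: none
Why: The aromatic propargyl Claisen rearrangement can only end at the free ortho carbon between the two oxygens (the other ortho carbon carries bromine), and the allenylphenol then closes to the 2,2-dimethylchromene by 1,5-hydrogen shift and oxa-6π electrocyclisation.

Step 9
Reactants: 19 8-bromo-2,2-dimethyl-5-(triisopropylsilyloxy)-2H-chromene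
Product: 20 [2,2-dimethyl-5-(triisopropylsilyloxy)-2H-chromen-8-yl]magnesium bromide (titrated THF solution)
Conditions: Mg turnings (I2-activated), THF, 50 °C
Reagents that add atoms: magnesium, [Mg]
Why: Insertion of magnesium into the aryl C–Br bond (Grignard formation) is routine for alkoxy-substituted aryl bromides, and neither the silyl ether nor the chromene alkene reacts with the metal.

Step 10
Reactants: 14 (4R,5R)-4,5-dicyclohexyl-2-[2-methoxy-3-(3-methylbut-2-enyl)-4,6-bis(triisopropylsilyloxy)benzyl]-1,3,2-dioxaborolane, 20 [2,2-dimethyl-5-(triisopropylsilyloxy)-2H-chromen-8-yl]magnesium bromide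
Product: 25 (4R,5R)-4,5-dicyclohexyl-2-{(1R)-1-[2,2-dimethyl-5-(triisopropylsilyloxy)-2H-chromen-8-yl]-2-[2-methoxy-3-(3-methylbut-2-enyl)-4,6-bis(triisopropylsilyloxy)phenyl]ethyl}-1,3,2-dioxaborolane, via dichloromethyllithium 21 (not isolated), via dichloromethyl borate 22 (not isolated), via α-chloro boronic ester 23 (not isolated), via aryl borate 24 (not isolated)
Conditions: CH2Cl2 (1.6 equiv), n-BuLi (1.3 equiv), THF, −100 °C; 14; ZnCl2 (1.5 equiv), −100 °C to rt; salts filtered off from pentane, crude 23 taken up in THF; 20 (1.5 equiv), −78 °C to rt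
Reagents that add atoms: dichloromethane, ClCCl
Why: n-BuLi deprotonates CH2Cl2 to LiCHCl2 (21), which adds to the boron of 14 to give borate 22; ZnCl2 then binds a ring oxygen and one of the two diastereotopic chlorides, and the ring A benzyl group shifts from boron to carbon anti to that chloride, which forms C3–C4 and the (1S)-α-chloro boronic ester 23. Grignard reagent 20 adds to the boron of 23 to give borate 24, whose electron-rich ring B aryl group migrates with inversion at carbon and expels chloride, which forms C3–C1′. Both events are 1,2-metallate rearrangements of the Matteson homologation type, the closest known case being chloride displacement on an α-chloro boronic ester by a Grignard reagent, and no ring is closed. C3 is controlled by the C2-symmetric (R,R)-diol on boron, which decides which chloride leaves in the first migration, and the second migration is stereospecific, so 25 should be the (1R) boronic ester that maps onto (3R) of the target. The step needs carbon rather than oxygen migration, no chloride-induced epimerisation of 23 and inert prenyl and chromene alkenes; the high migratory aptitude of benzyl and aryl groups, ZnCl2 as chloride scavenger and the purely anionic reagents secure these. Because ring A is delivered as the migrating benzyl group, its congested carbon C4a, flanked by two ortho substituents, takes no part in bond formation.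

Step 11
Reactants: 25 (4R,5R)-4,5-dicyclohexyl-2-{(1R)-1-[2,2-dimethyl-5-(triisopropylsilyloxy)-2H-chromen-8-yl]-2-[2-methoxy-3-(3-methylbut-2-enyl)-4,6-bis(triisopropylsilyloxy)phenyl]ethyl}-1,3,2-dioxaborolane
Product: 27 (4R,5R)-4,5-dicyclohexyl-2-{(2R)-2-[2,2-dimethyl-5-(triisopropylsilyloxy)-2H-chromen-8-yl]-3-[2-methoxy-3-(3-methylbut-2-enyl)-4,6-bis(triisopropylsilyloxy)phenyl]propyl}-1,3,2-dioxaborolane, via chloromethyl borate 26 (not isolated)
Conditions: BrCH2Cl (2.5 equiv), n-BuLi (2.0 equiv, added last), THF, −78 °C to rt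
Reagents that add atoms: bromochloromethane, ClCBr
Why: Chloromethyllithium formed in the presence of the boronic ester adds to boron and the secondary carbon migrates with retention (Matteson one-carbon homologation), which inserts C2 and turns the sensitive benzylic boronic ester into a primary one without touching C3.

Step 12
Reactants: 27 (4R,5R)-4,5-dicyclohexyl-2-{(2R)-2-[2,2-dimethyl-5-(triisopropylsilyloxy)-2H-chromen-8-yl]-3-[2-methoxy-3-(3-methylbut-2-enyl)-4,6-bis(triisopropylsilyloxy)phenyl]propyl}-1,3,2-dioxaborolane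
Product: 28 (2R)-2-[2,2-dimethyl-5-(triisopropylsilyloxy)-2H-chromen-8-yl]-3-[2-methoxy-3-(3-methylbut-2-enyl)-4,6-bis(triisopropylsilyloxy)phenyl]propan-1-ol
Conditions: NaBO3·4H2O, THF/H2O (1:1), rt
Reagents that add atoms: sodium perborate tetrahydrate NaBO3·4H2O, [Na+].[Na+].O[B-]1(O)OO[B-](O)(O)OO1 (anion drawn as its dimer)
Why: Perborate oxidation of the C–B bond proceeds by 1,2-shift of the primary carbon from boron to oxygen, is mild enough for the aryl silyl ethers and both alkenes, and releases the diol auxiliary.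

Step 13
Reactants: 28 (2R)-2-[2,2-dimethyl-5-(triisopropylsilyloxy)-2H-chromen-8-yl]-3-[2-methoxy-3-(3-methylbut-2-enyl)-4,6-bis(triisopropylsilyloxy)phenyl]propan-1-ol
Product: 29 4-[(2R)-3-hydroxy-2-(5-hydroxy-2,2-dimethyl-2H-chromen-8-yl)propyl]-5-methoxy-6-(3-methylbut-2-enyl)benzene-1,3-diol
Conditions: TBAF (3.5 equiv), AcOH (3.5 equiv), THF, 0 °C, under Ar
Reagents that add atoms: none
Why: Fluoride cleaves the three aryl silyl ethers through Si–F bond formation, and the AcOH buffer keeps the electron-rich phenols protonated so that they are not oxidised.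

Step 14
Reactants: 29 4-[(2R)-3-hydroxy-2-(5-hydroxy-2,2-dimethyl-2H-chromen-8-yl)propyl]-5-methoxy-6-(3-methylbut-2-enyl)benzene-1,3-diol
Product: 30 (3R)-3-(5-hydroxy-2,2-dimethyl-2H-chromen-8-yl)-5-methoxy-6-(3-methylbut-2-enyl)chroman-7-ol
Conditions: PPh3, DIAD (betaine pre-formed), THF (0.01 M), 0 °C to rt
Reagents that add atoms: none
Why: In this Mitsunobu etherification the primary alcohol is activated as its alkoxyphosphonium ion and displaced 6-exo-tet by the only phenol that can reach it, the C8a hydroxyl, at C2 and not at C3, while high dilution disfavours intermolecular etherification by the other two phenols.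

**Compound list**

1 | 5-methoxybenzene-1,3-diol (5-methoxyresorcinol) | COc1cc(O)cc(O)c1 | starting material
2 | 1-methoxy-3,5-bis(triisopropylsilyloxy)benzene | COc1cc(O[Si](C(C)C)(C(C)C)C(C)C)cc(O[Si](C(C)C)(C(C)C)C(C)C)c1 | intermediate
3 | 2-bromo-1-methoxy-3,5-bis(triisopropylsilyloxy)benzene | COc1cc(O[Si](C(C)C)(C(C)C)C(C)C)cc(O[Si](C(C)C)(C(C)C)C(C)C)c1Br | intermediate
4 | 2,4-dibromo-3-methoxy-1,5-bis(triisopropylsilyloxy)benzene | COc1c(Br)c(O[Si](C(C)C)(C(C)C)C(C)C)cc(O[Si](C(C)C)(C(C)C)C(C)C)c1Br | intermediate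
5 | 1-bromo-3-methylbut-2-ene (prenyl bromide) | CC(C)=CCBr | starting material
6 | [3-bromo-2-methoxy-4,6-bis(triisopropylsilyloxy)phenyl]lithium | [Li]c1c(OC)c(Br)c(O[Si](C(C)C)(C(C)C)C(C)C)cc1O[Si](C(C)C)(C(C)C)C(C)C | intermediate
7 | 2-bromo-3-methoxy-4-(3-methylbut-2-enyl)-1,5-bis(triisopropylsilyloxy)benzene | COc1c(CC=C(C)C)c(O[Si](C(C)C)(C(C)C)C(C)C)cc(O[Si](C(C)C)(C(C)C)C(C)C)c1Br | intermediate
8 | (1R,2R)-1,2-dicyclohexylethane-1,2-diol | O[C@H](C1CCCCC1)[C@H](O)C1CCCCC1 | starting material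
9 | lithium (chloromethyl)triisopropoxyborate | [Li+].ClC[B-](OC(C)C)(OC(C)C)OC(C)C | intermediate
10 | diisopropyl (chloromethyl)boronate | ClCB(OC(C)C)OC(C)C | intermediate
11 | (4R,5R)-2-(chloromethyl)-4,5-dicyclohexyl-1,3,2-dioxaborolane | ClCB1O[C@H](C2CCCCC2)[C@@H](C2CCCCC2)O1 | intermediate
12 | [2-methoxy-3-(3-methylbut-2-enyl)-4,6-bis(triisopropylsilyloxy)phenyl]lithium | [Li]c1c(OC)c(CC=C(C)C)c(O[Si](C(C)C)(C(C)C)C(C)C)cc1O[Si](C(C)C)(C(C)C)C(C)C | intermediate
13 | lithium (4R,5R)-2-(chloromethyl)-4,5-dicyclohexyl-2-[2-methoxy-3-(3-methylbut-2-enyl)-4,6-bis(triisopropylsilyloxy)phenyl]-1,3,2-dioxaborolan-2-uide | [Li+].COc1c(CC=C(C)C)c(O[Si](C(C)C)(C(C)C)C(C)C)cc(O[Si](C(C)C)(C(C)C)C(C)C)c1[B-]1(CCl)O[C@H](C2CCCCC2)[C@@H](C2CCCCC2)O1 | intermediate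
14 | (4R,5R)-4,5-dicyclohexyl-2-[2-methoxy-3-(3-methylbut-2-enyl)-4,6-bis(triisopropylsilyloxy)benzyl]-1,3,2-dioxaborolane | COc1c(CC=C(C)C)c(O[Si](C(C)C)(C(C)C)C(C)C)cc(O[Si](C(C)C)(C(C)C)C(C)C)c1CB1O[C@H](C2CCCCC2)[C@@H](C2CCCCC2)O1 | intermediate
15 | 4-bromobenzene-1,3-diol (4-bromoresorcinol) | Oc1ccc(Br)c(O)c1 | starting material
16 | 2-bromo-5-(triisopropylsilyloxy)phenol | Oc1cc(O[Si](C(C)C)(C(C)C)C(C)C)ccc1Br | intermediate
17 | 1-bromo-2-(2-methylbut-3-yn-2-yloxy)-4-(triisopropylsilyloxy)benzene | C#CC(C)(C)Oc1cc(O[Si](C(C)C)(C(C)C)C(C)C)ccc1Br | intermediate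
18 | 6-bromo-2-(3-methylbuta-1,2-dienyl)-3-(triisopropylsilyloxy)phenol | CC(C)=C=Cc1c(O)c(Br)ccc1O[Si](C(C)C)(C(C)C)C(C)C | intermediate
19 | 8-bromo-2,2-dimethyl-5-(triisopropylsilyloxy)-2H-chromene | CC1(C)C=Cc2c(O[Si](C(C)C)(C(C)C)C(C)C)ccc(Br)c2O1 | intermediate
20 | [2,2-dimethyl-5-(triisopropylsilyloxy)-2H-chromen-8-yl]magnesium bromide | CC1(C)C=Cc2c(O[Si](C(C)C)(C(C)C)C(C)C)ccc([Mg]Br)c2O1 | intermediate
21 | dichloromethyllithium | [Li]C(Cl)Cl | intermediate
22 | lithium (4R,5R)-4,5-dicyclohexyl-2-(dichloromethyl)-2-[2-methoxy-3-(3-methylbut-2-enyl)-4,6-bis(triisopropylsilyloxy)benzyl]-1,3,2-dioxaborolan-2-uide | [Li+].COc1c(CC=C(C)C)c(O[Si](C(C)C)(C(C)C)C(C)C)cc(O[Si](C(C)C)(C(C)C)C(C)C)c1C[B-]1(C(Cl)Cl)O[C@H](C2CCCCC2)[C@@H](C2CCCCC2)O1 | intermediate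
23 | (4R,5R)-2-{(1S)-1-chloro-2-[2-methoxy-3-(3-methylbut-2-enyl)-4,6-bis(triisopropylsilyloxy)phenyl]ethyl}-4,5-dicyclohexyl-1,3,2-dioxaborolane | COc1c(CC=C(C)C)c(O[Si](C(C)C)(C(C)C)C(C)C)cc(O[Si](C(C)C)(C(C)C)C(C)C)c1C[C@@H](Cl)B1O[C@H](C2CCCCC2)[C@@H](C2CCCCC2)O1 | intermediate
24 | bromomagnesium (4R,5R)-2-{(1S)-1-chloro-2-[2-methoxy-3-(3-methylbut-2-enyl)-4,6-bis(triisopropylsilyloxy)phenyl]ethyl}-4,5-dicyclohexyl-2-[2,2-dimethyl-5-(triisopropylsilyloxy)-2H-chromen-8-yl]-1,3,2-dioxaborolan-2-uide | Br[Mg+].COc1c(CC=C(C)C)c(O[Si](C(C)C)(C(C)C)C(C)C)cc(O[Si](C(C)C)(C(C)C)C(C)C)c1C[C@@H](Cl)[B-]1(c2ccc(O[Si](C(C)C)(C(C)C)C(C)C)c3c2OC(C)(C)C=C3)O[C@H](C2CCCCC2)[C@@H](C2CCCCC2)O1 | intermediate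
25 | (4R,5R)-4,5-dicyclohexyl-2-{(1R)-1-[2,2-dimethyl-5-(triisopropylsilyloxy)-2H-chromen-8-yl]-2-[2-methoxy-3-(3-methylbut-2-enyl)-4,6-bis(triisopropylsilyloxy)phenyl]ethyl}-1,3,2-dioxaborolane | COc1c(CC=C(C)C)c(O[Si](C(C)C)(C(C)C)C(C)C)cc(O[Si](C(C)C)(C(C)C)C(C)C)c1C[C@H](c1ccc(O[Si](C(C)C)(C(C)C)C(C)C)c2c1OC(C)(C)C=C2)B1O[C@H](C2CCCCC2)[C@@H](C2CCCCC2)O1 | intermediate
26 | lithium (4R,5R)-2-(chloromethyl)-4,5-dicyclohexyl-2-{(1R)-1-[2,2-dimethyl-5-(triisopropylsilyloxy)-2H-chromen-8-yl]-2-[2-methoxy-3-(3-methylbut-2-enyl)-4,6-bis(triisopropylsilyloxy)phenyl]ethyl}-1,3,2-dioxaborolan-2-uide | [Li+].COc1c(CC=C(C)C)c(O[Si](C(C)C)(C(C)C)C(C)C)cc(O[Si](C(C)C)(C(C)C)C(C)C)c1C[C@H](c1ccc(O[Si](C(C)C)(C(C)C)C(C)C)c2c1OC(C)(C)C=C2)[B-]1(CCl)O[C@H](C2CCCCC2)[C@@H](C2CCCCC2)O1 | intermediate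
27 | (4R,5R)-4,5-dicyclohexyl-2-{(2R)-2-[2,2-dimethyl-5-(triisopropylsilyloxy)-2H-chromen-8-yl]-3-[2-methoxy-3-(3-methylbut-2-enyl)-4,6-bis(triisopropylsilyloxy)phenyl]propyl}-1,3,2-dioxaborolane | COc1c(CC=C(C)C)c(O[Si](C(C)C)(C(C)C)C(C)C)cc(O[Si](C(C)C)(C(C)C)C(C)C)c1C[C@H](c1ccc(O[Si](C(C)C)(C(C)C)C(C)C)c2c1OC(C)(C)C=C2)CB1O[C@H](C2CCCCC2)[C@@H](C2CCCCC2)O1 | intermediate
28 | (2R)-2-[2,2-dimethyl-5-(triisopropylsilyloxy)-2H-chromen-8-yl]-3-[2-methoxy-3-(3-methylbut-2-enyl)-4,6-bis(triisopropylsilyloxy)phenyl]propan-1-ol | COc1c(CC=C(C)C)c(O[Si](C(C)C)(C(C)C)C(C)C)cc(O[Si](C(C)C)(C(C)C)C(C)C)c1C[C@H](c1ccc(O[Si](C(C)C)(C(C)C)C(C)C)c2c1OC(C)(C)C=C2)CO | intermediate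
29 | 4-[(2R)-3-hydroxy-2-(5-hydroxy-2,2-dimethyl-2H-chromen-8-yl)propyl]-5-methoxy-6-(3-methylbut-2-enyl)benzene-1,3-diol | COc1c(CC=C(C)C)c(O)cc(O)c1C[C@H](c1ccc(O)c2c1OC(C)(C)C=C2)CO | intermediate
30 | (3R)-3-(5-hydroxy-2,2-dimethyl-2H-chromen-8-yl)-5-methoxy-6-(3-methylbut-2-enyl)chroman-7-ol | COc1c(CC=C(C)C)c(O)cc2c1C[C@H](c1ccc(O)c3c1OC(C)(C)C=C3)CO2 | target

**Step count and risks**

Total steps: 14 (ring A branch: steps 1–3 and 5; boron reagent: step 4; ring B branch: steps 6–9; joint part: steps 10–14).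
Longest linear sequence: 9 steps (1, 2, 3, 5, 10, 11, 12, 13, 14; the ring B branch 6–9 followed by 10–14 is equally long).

Steps most likely to fail:

1. Step 2. The second bromination may lose site control and attack the carbon between the two silyloxy groups, or a third bromine may enter. The fallback fixes the bromine positions before the methoxy group exists; it sets out from 15 and returns at 4. Bromination of 15 (Br2, AcOH, 0 °C) at the carbon para to the 3-hydroxyl should give 4,6-dibromobenzene-1,3-diol F1. TIPSOTf and 2,6-lutidine convert it to 1,5-dibromo-2,4-bis(triisopropylsilyloxy)benzene F2. LiN(iPr)2 in THF at −78 °C should remove the only acidic ring hydrogen, the one between the two bromines, to give [2,6-dibromo-3,5-bis(triisopropylsilyloxy)phenyl]lithium F3. Trapping with B(OMe)3 gives lithium [2,6-dibromo-3,5-bis(triisopropylsilyloxy)phenyl]trimethoxyborate F4, and H2O2 oxidises it to 2,6-dibromo-3,5-bis(triisopropylsilyloxy)phenol F5. O-Methylation with MeI and K2CO3 in acetone then gives 4.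

2. Step 10. Borate formation and aryl migration with the ortho-oxygenated Grignard reagent on the hindered α-chloro boronic ester may be slow, so that oxygen migration, β-elimination or chloride-induced epimerisation take over. The fallback keeps a boron-to-carbon 1,2-shift for the C3–C1′ bond but uses reagent control by a lithiated carbamate; it sets out from 7 and 20 and returns at 28. Aryllithium 12, generated from 7 as in step 5, is opened onto ethylene oxide with BF3·OEt2 to give 2-[2-methoxy-3-(3-methylbut-2-enyl)-4,6-bis(triisopropylsilyloxy)phenyl]ethanol F6. N,N-Diisopropylcarbamoyl chloride and Et3N convert it to 2-[2-methoxy-3-(3-methylbut-2-enyl)-4,6-bis(triisopropylsilyloxy)phenyl]ethyl N,N-diisopropylcarbamate F7. Grignard reagent 20 and 2-isopropoxy-4,4,5,5-tetramethyl-1,3,2-dioxaborolane give 2-[2,2-dimethyl-5-(triisopropylsilyloxy)-2H-chromen-8-yl]-4,4,5,5-tetramethyl-1,3,2-dioxaborolane F8. Deprotonation of F7 with s-BuLi and (−)-sparteine in Et2O at −78 °C should give the (S)-α-lithiated carbamate F9, which adds F8 with retention to give the lithium borate F10. On warming with MgBr2·OEt2 the aryl group should migrate with inversion and expel the carbamate, giving the (1R) pinacol boronic ester F11, the pinacol counterpart of 25. Homologation as in step 11, through the chloromethyl borate F12, gives the (2R) primary pinacol boronic ester F13, and perborate oxidation as in step 12 gives 28.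

3. Step 14. The two phenols that cannot cyclise may be etherified intermolecularly, or the azodicarboxylate may aminate the electron-rich phenol rings. The fallback closes the ring by phenoxide displacement without an azo reagent; it sets out from 28 and returns at 30. MsCl and Et3N in CH2Cl2 at 0 °C convert 28 to (2R)-2-[2,2-dimethyl-5-(triisopropylsilyloxy)-2H-chromen-8-yl]-3-[2-methoxy-3-(3-methylbut-2-enyl)-4,6-bis(triisopropylsilyloxy)phenyl]propyl methanesulfonate F14. TBAF in dilute THF at 0 °C to rt then removes the three silyl groups; the C8a phenoxide, once free, should displace the mesylate 6-exo-tet, and the other two phenols are protonated on work-up to give 30.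

**Further compounds**

F1 | step 2 | 4,6-dibromobenzene-1,3-diol | Oc1cc(O)c(Br)cc1Br
F2 | step 2 | 1,5-dibromo-2,4-bis(triisopropylsilyloxy)benzene | Brc1cc(Br)c(O[Si](C(C)C)(C(C)C)C(C)C)cc1O[Si](C(C)C)(C(C)C)C(C)C
F3 | step 2 | [2,6-dibromo-3,5-bis(triisopropylsilyloxy)phenyl]lithium | [Li]c1c(Br)c(O[Si](C(C)C)(C(C)C)C(C)C)cc(O[Si](C(C)C)(C(C)C)C(C)C)c1Br
F4 | step 2 | lithium [2,6-dibromo-3,5-bis(triisopropylsilyloxy)phenyl]trimethoxyborate | [Li+].CO[B-](OC)(OC)c1c(Br)c(O[Si](C(C)C)(C(C)C)C(C)C)cc(O[Si](C(C)C)(C(C)C)C(C)C)c1Br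
F5 | step 2 | 2,6-dibromo-3,5-bis(triisopropylsilyloxy)phenol | Oc1c(Br)c(O[Si](C(C)C)(C(C)C)C(C)C)cc(O[Si](C(C)C)(C(C)C)C(C)C)c1Br
F6 | step 10 | 2-[2-methoxy-3-(3-methylbut-2-enyl)-4,6-bis(triisopropylsilyloxy)phenyl]ethanol | COc1c(CC=C(C)C)c(O[Si](C(C)C)(C(C)C)C(C)C)cc(O[Si](C(C)C)(C(C)C)C(C)C)c1CCO
F7 | step 10 | 2-[2-methoxy-3-(3-methylbut-2-enyl)-4,6-bis(triisopropylsilyloxy)phenyl]ethyl N,N-diisopropylcarbamate | COc1c(CC=C(C)C)c(O[Si](C(C)C)(C(C)C)C(C)C)cc(O[Si](C(C)C)(C(C)C)C(C)C)c1CCOC(=O)N(C(C)C)C(C)C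
F8 | step 10 | 2-[2,2-dimethyl-5-(triisopropylsilyloxy)-2H-chromen-8-yl]-4,4,5,5-tetramethyl-1,3,2-dioxaborolane | CC1(C)OB(OC1(C)C)c1ccc(O[Si](C(C)C)(C(C)C)C(C)C)c2c1OC(C)(C)C=C2
F9 | step 10 | (1S)-1-lithio-2-[2-methoxy-3-(3-methylbut-2-enyl)-4,6-bis(triisopropylsilyloxy)phenyl]ethyl N,N-diisopropylcarbamate (as its sparteine complex) | COc1c(CC=C(C)C)c(O[Si](C(C)C)(C(C)C)C(C)C)cc(O[Si](C(C)C)(C(C)C)C(C)C)c1C[C@H]([Li])OC(=O)N(C(C)C)C(C)C
F10 | step 10 | lithium 2-{(1S)-1-(N,N-diisopropylcarbamoyloxy)-2-[2-methoxy-3-(3-methylbut-2-enyl)-4,6-bis(triisopropylsilyloxy)phenyl]ethyl}-2-[2,2-dimethyl-5-(triisopropylsilyloxy)-2H-chromen-8-yl]-4,4,5,5-tetramethyl-1,3,2-dioxaborolan-2-uide | [Li+].COc1c(CC=C(C)C)c(O[Si](C(C)C)(C(C)C)C(C)C)cc(O[Si](C(C)C)(C(C)C)C(C)C)c1C[C@H]([B-]1(c2ccc(O[Si](C(C)C)(C(C)C)C(C)C)c3c2OC(C)(C)C=C3)OC(C)(C)C(C)(C)O1)OC(=O)N(C(C)C)C(C)C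
F11 | step 10 | 2-{(1R)-1-[2,2-dimethyl-5-(triisopropylsilyloxy)-2H-chromen-8-yl]-2-[2-methoxy-3-(3-methylbut-2-enyl)-4,6-bis(triisopropylsilyloxy)phenyl]ethyl}-4,4,5,5-tetramethyl-1,3,2-dioxaborolane | COc1c(CC=C(C)C)c(O[Si](C(C)C)(C(C)C)C(C)C)cc(O[Si](C(C)C)(C(C)C)C(C)C)c1C[C@H](c1ccc(O[Si](C(C)C)(C(C)C)C(C)C)c2c1OC(C)(C)C=C2)B1OC(C)(C)C(C)(C)O1
F12 | step 10 | lithium 2-(chloromethyl)-2-{(1R)-1-[2,2-dimethyl-5-(triisopropylsilyloxy)-2H-chromen-8-yl]-2-[2-methoxy-3-(3-methylbut-2-enyl)-4,6-bis(triisopropylsilyloxy)phenyl]ethyl}-4,4,5,5-tetramethyl-1,3,2-dioxaborolan-2-uide | [Li+].COc1c(CC=C(C)C)c(O[Si](C(C)C)(C(C)C)C(C)C)cc(O[Si](C(C)C)(C(C)C)C(C)C)c1C[C@H](c1ccc(O[Si](C(C)C)(C(C)C)C(C)C)c2c1OC(C)(C)C=C2)[B-]1(CCl)OC(C)(C)C(C)(C)O1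
F13 | step 10 | 2-{(2R)-2-[2,2-dimethyl-5-(triisopropylsilyloxy)-2H-chromen-8-yl]-3-[2-methoxy-3-(3-methylbut-2-enyl)-4,6-bis(triisopropylsilyloxy)phenyl]propyl}-4,4,5,5-tetramethyl-1,3,2-dioxaborolane | COc1c(CC=C(C)C)c(O[Si](C(C)C)(C(C)C)C(C)C)cc(O[Si](C(C)C)(C(C)C)C(C)C)c1C[C@H](c1ccc(O[Si](C(C)C)(C(C)C)C(C)C)c2c1OC(C)(C)C=C2)CB1OC(C)(C)C(C)(C)O1
F14 | step 14 | (2R)-2-[2,2-dimethyl-5-(triisopropylsilyloxy)-2H-chromen-8-yl]-3-[2-methoxy-3-(3-methylbut-2-enyl)-4,6-bis(triisopropylsilyloxy)phenyl]propyl methanesulfonate | COc1c(CC=C(C)C)c(O[Si](C(C)C)(C(C)C)C(C)C)cc(O[Si](C(C)C)(C(C)C)C(C)C)c1C[C@H](c1ccc(O[Si](C(C)C)(C(C)C)C(C)C)c2c1OC(C)(C)C=C2)COS(C)(=O)=O
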